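**Retrosynthetic overview**

1. The target is a tetramer (units 1 to 4). The strategy rests on ring C of unit 2, the only 2S,3S flavan: its C2 aryl, C3 oxygen and C4 aryl are all cis, and C4 is bonded to C8 of unit 3.
2. Last disconnections: hydrogenolysis of 20 benzyl ethers and one aryl bromide; before it the unit 1 C4–unit 2 C6 bond (3,4-cis in unit 1) by addition of the 6-lithio trimer to a unit 1 4-ketone and ionic hydrogenation.
3. Key disconnection: ring C of unit 2 (bonds O1–C2 and C3–C4) by an oxa-[4+2] between the ortho-quinone methide made of ring A of unit 2 plus the exocyclic C4 that carries unit 3, and a Z 2-arylethenyl acetate, under a chiral phosphoric acid.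
4. The carbinol precursor comes from the 8-magnesio unit 3–4 dimer and a ring A salicylaldehyde. The dimer comes from two epicatechin halves by a C4→C6 Friedel–Crafts union (iodide at C8 of unit 3 as cap and later handle, bromide at C8 of unit 4 as block).
5. Ring order: all rings of units 1, 3 and 4 and rings A and B of unit 2 are carried in from starting materials; only ring C of unit 2 is built (step 16).

Key step: step 16

Remark on spectator groups: the precursor 17 and the product 22 of the key step carry a bromide at C8 of unit 4 (it forces the unit 3–unit 4 bond to C6 and leaves in step 23) and an iodide at C6 of unit 2 (without it the later union with unit 1 could not be directed to C6 instead of C8).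

Assumption: which antipode of the phosphoric acid is matched with the chiral dimer has to be found by running both; the (R) acid is written.

**Route**

Step 1
Reactants: 1 (−)-epicatechin
Product: 2 5,7,3',4'-tetra-O-benzylepicatechin (2R,3R; 3-OH free)
Conditions: BnBr (4.4 equiv), K2CO3, DMF, 0 °C to rt
Reagents that add atoms: benzyl bromide, BrCc1ccccc1
Why: Williamson etherification; under carbonate only the four phenols are ionised, so the secondary 3-OH and both stereocentres stay untouched.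

Step 2
Reactants: 2 5,7,3',4'-tetra-O-benzylepicatechin
Product: 3 3,5,7,3',4'-penta-O-benzylepicatechin
Conditions: NaH, BnBr, Bu4NI (cat.), DMF, 0 °C to rt
Reagents that add atoms: benzyl bromide, BrCc1ccccc1
Why: Williamson etherification of the sodium alkoxide of the 3-OH, with no change at C2 or C3.

Step 3
Reactants: 3 3,5,7,3',4'-penta-O-benzylepicatechin
Product: 4 8-bromo-3,5,7,3',4'-penta-O-benzylepicatechin
Conditions: NBS (1.0 equiv), CH2Cl2, −40 to 0 °C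
Reagents that add atoms: N-bromosuccinimide, O=C1CCC(=O)N1Br
Why: Electrophilic aromatic bromination goes to C8, the most nucleophilic and least hindered position of ring A; the bromide later blocks C8 of unit 4.

Step 4
Reactants: 3 3,5,7,3',4'-penta-O-benzylepicatechin
Product: 5 4β-(2-ethoxyethoxy)-3,5,7,3',4'-penta-O-benzylepicatechin (C4–O trans to C3–O)
Conditions: DDQ (2 equiv), EtOCH2CH2OH (5 equiv), CH2Cl2, rt
Reagents that add atoms: 2-ethoxyethanol, CCOCCO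
Why: DDQ benzylic oxidation (hydride abstraction at C4 gives a ring-A-stabilised cation); the alcohol adds on the face opposite the cis 2-aryl and 3-benzyloxy groups, giving the 4β ether.

Step 5
Reactants: 5 4β-(2-ethoxyethoxy)-3,5,7,3',4'-penta-O-benzylepicatechin
Product: 6 8-iodo-4β-(2-ethoxyethoxy)-3,5,7,3',4'-penta-O-benzylepicatechin
Conditions: NIS (1.05 equiv), CH2Cl2, 0 °C, dark
Reagents that add atoms: N-iodosuccinimide, O=C1CCC(=O)N1I
Why: Electrophilic aromatic iodination at C8 as in step 3; the iodide stops self-condensation of the electrophile and is the later metalation site of unit 3.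

Step 6
Reactants: 6 8-iodo-4β-(2-ethoxyethoxy)-3,5,7,3',4'-penta-O-benzylepicatechin; 4 8-bromo-3,5,7,3',4'-penta-O-benzylepicatechin (2 equiv)
Product: 7 unit 3–4 dimer, 8-iodo-penta-O-benzylepicatechin-(4β→6)-8-bromo-penta-O-benzylepicatechin
Conditions: BF3·OEt2, CH2Cl2, −78 to −40 °C
Reagents that add atoms: none
Why: Lewis-acid Friedel–Crafts coupling through the flavan-4-yl cation; C6 is the only free ring A position of 4, and attack on the face opposite the cis 2-aryl and 3-benzyloxy groups sets C4 of unit 3 as 4β (3,4-trans).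

Step 7
Reactants: 8 3,5-bis(benzyloxy)phenol
Product: 9 [3,5-bis(benzyloxy)phenoxy]triisopropylsilane
Conditions: i-Pr3SiCl, imidazole, DMF, rt
Reagents that add atoms: chlorotriisopropylsilane, CC(C)[Si](Cl)(C(C)C)C(C)C
Why: Silylation of the phenol; the bulky, non-directing silyl ether shields its two ortho positions in the next step.

Step 8
Reactants: 9 [3,5-bis(benzyloxy)phenoxy]triisopropylsilane
Product: 11 [3,5-bis(benzyloxy)-4-iodophenoxy]triisopropylsilane, via aryllithium 10 (not isolated)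
Conditions: n-BuLi, THF, 0 °C; then I2, −78 to 0 °C
Reagents that add atoms: iodine, II
Why: Directed ortho-metalation at the carbon between the two benzyloxy groups (cooperative direction, the silyloxy side being blocked), then iodinolysis; symmetry makes the position unambiguous.

Step 9
Reactants: 11 [3,5-bis(benzyloxy)-4-iodophenoxy]triisopropylsilane
Product: 12 3,5-bis(benzyloxy)-4-iodophenol
Conditions: Bu4NF, THF, 0 °C
Reagents that add atoms: none
Why: Fluoride cleavage of the aryl silyl ether; benzyl ethers and the aryl iodide are inert.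

Step 10
Reactants: 12 3,5-bis(benzyloxy)-4-iodophenol
Product: 13 2,4-bis(benzyloxy)-6-hydroxy-3-iodobenzaldehyde
Conditions: MgCl2, Et3N, (CH2O)n, MeCN, 80 °C
Reagents that add atoms: paraformaldehyde (reacts as formaldehyde), C=O
Why: Casnati–Skattebøl ortho-formylation through the magnesium phenoxide; the two ortho positions are equivalent, so one aldehyde results with iodine between the two benzyloxy groups.

Step 11
Reactants: 13 2,4-bis(benzyloxy)-6-hydroxy-3-iodobenzaldehyde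
Product: 14 2,4-bis(benzyloxy)-6-(tert-butyldimethylsilyloxy)-3-iodobenzaldehyde
Conditions: t-BuMe2SiCl, imidazole, DMF, rt
Reagents that add atoms: tert-butyl(chloro)dimethylsilane, CC(C)(C)[Si](C)(C)Cl
Why: Silylation of the phenol, so that the aldehyde stays electrophilic and does not quench the arylmagnesium of step 12.

Step 12
Reactants: 7 unit 3–4 dimer (8-iodide); 14 2,4-bis(benzyloxy)-6-(tert-butyldimethylsilyloxy)-3-iodobenzaldehyde
Product: 16 silyl-protected diaryl carbinol (carbinol carbon bonded to C8 of unit 3 and to C1 of the ring A aryl; both carbinol epimers), via arylmagnesium chloride 15 (not isolated)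
Conditions: i-PrMgCl·LiCl (1.0 equiv), THF, −20 to 0 °C; then 14, −40 to 0 °C; aq. NH4Cl
Reagents that add atoms: none
Why: Iodine–magnesium exchange (the electron-rich aryl bromide of unit 4 does not exchange) followed by 1,2-addition to the aldehyde, which outruns aryl–aryl exchange with the iodide of 14; the carbinol configuration is lost again in step 16.

Step 13
Reactants: 16 silyl-protected diaryl carbinol
Product: 17 [2,4-bis(benzyloxy)-6-hydroxy-3-iodophenyl](C8 of unit 3 of the dimer)methanol, both carbinol epimers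
Conditions: Bu4NF, AcOH (1:1), THF, 0 °C
Reagents that add atoms: none
Why: Buffered fluoride desilylation frees the phenol without ionising the acid-labile doubly benzylic carbinol.

Step 14
Reactants: 18 3,4-bis(benzyloxy)benzaldehyde
Product: 19 1,2-bis(benzyloxy)-4-ethynylbenzene
Conditions: MeC(O)C(N2)P(O)(OMe)2, K2CO3, MeOH/THF, rt
Reagents that add atoms: dimethyl (1-diazo-2-oxopropyl)phosphonate, COP(=O)(OC)C(=[N+]=[N-])C(C)=O
Why: Ohira–Bestmann (Seyferth–Gilbert) homologation of an aryl aldehyde to the terminal alkyne.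

Step 15
Reactants: 19 1,2-bis(benzyloxy)-4-ethynylbenzene
Product: 20 (Z)-2-[3,4-bis(benzyloxy)phenyl]ethenyl acetate
Conditions: AcOH (1.5 equiv), [Ru(η3-CH2C(CH3)CH2)2(Ph2P(CH2)4PPh2)] (2 mol %), toluene, 45 °C
Reagents that add atoms: acetic acid, CC(=O)O
Why: Ruthenium-catalysed anti-Markovnikov addition of a carboxylic acid to a terminal alkyne through a vinylidene complex, which delivers the Z enol ester.

Step 16
Reactants: 17 ortho-hydroxy diaryl carbinol; 20 (Z)-2-[3,4-bis(benzyloxy)phenyl]ethenyl acetate (3 equiv)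
Product: 22 cycloadduct trimer (unit 2: 3-O-acetyl-6-iodo-5,7,3',4'-tetra-O-benzyl-ent-epicatechin; 2S,3S; C2 aryl/C3 acetoxy/C4 aryl all cis; C4 bonded to C8 of unit 3), via ortho-quinone methide 21 (not isolated)
Conditions: (R)-3,3'-bis(2,4,6-triisopropylphenyl)-1,1'-binaphthalene-2,2'-diyl hydrogen phosphate (10 mol %), 5 Å molecular sieves, toluene, −20 °C to rt
Reagents that add atoms: none
Why: Proposed new method: the phosphoric acid ionises the doubly benzylic carbinol of 17, which loses one molecule of water (taken up by the sieves) and gives the (E)-ortho-quinone methide 21, held to the chiral phosphate by hydrogen bond and ion pairing, and the electron-rich Z alkene 20 adds across its O=C–C=C unit in an inverse-demand oxa-[4+2] in which the C3–C4 bond leads and O1 closes on the carbon that bears the cation-stabilising 3,4-bis(benzyloxy)phenyl group, which also fixes the regiochemistry (aryl at C2, acetoxy at C3). The closest known reaction type is the chiral-Brønsted-acid-catalysed oxa-Diels–Alder of in situ ortho-quinone methides with styrenes; the extension is the 2-acyloxy group on the styrene. Ring C of unit 2 is closed as the six-membered ring of a concerted, asynchronous hetero-Diels–Alder addition and not by a separate cyclisation. C4 is set by the face of 21 that the catalyst leaves open; C3 and C2 follow from it, because the Z geometry gives 2,3-cis and the endo position of the aryl group under the quinone methide gives 2,4-cis, so one catalyst-controlled facial choice gives the all-cis 2S,3S array. The step needs facial, endo and regioselectivity and retention of the alkene geometry; the E geometry of 21 (unit 3 aryl turned away from the catalyst-bound oxygen), the tight ion pair in toluene and the low temperature should secure them and should suppress a free C2 cation (acetoxonium formation, scrambling of C2). As 17 is itself chiral, the matched antipode of the acid has to be used.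

Step 17
Reactants: 22 cycloadduct trimer (3-O-acetyl on unit 2)
Product: 23 trimer with free 3-OH on unit 2 (all-cis)
Conditions: K2CO3, MeOH/THF, rt
Reagents that add atoms: none
Why: Base-catalysed transesterification removes the acetate without touching the benzylic stereocentres, aryl halides or benzyl ethers.

Step 18
Reactants: 23 trimer with free 3-OH on unit 2
Product: 24 perbenzylated 6-iodo trimer (unit 2 3-O-benzyl)
Conditions: NaH, BnBr, Bu4NI (cat.), DMF, 0 °C to rt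
Reagents that add atoms: benzyl bromide, BrCc1ccccc1
Why: Williamson etherification replaces the acetate by a group that survives the aryllithium of step 21 and leaves in step 23.

Step 19
Reactants: 3 3,5,7,3',4'-penta-O-benzylepicatechin
Product: 25 4β-hydroxy-3,5,7,3',4'-penta-O-benzylepicatechin
Conditions: DDQ, CH2Cl2/H2O, rt
Reagents that add atoms: water, O
Why: DDQ benzylic oxidation at C4 as in step 4, with water as the nucleophile; the new carbinol centre is removed in step 20.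

Step 20
Reactants: 25 4β-hydroxy-3,5,7,3',4'-penta-O-benzylepicatechin
Product: 26 (2R,3S)-3,5,7-tris(benzyloxy)-2-[3,4-bis(benzyloxy)phenyl]chroman-4-one (unit 1 ketone; 2,3-cis)
Conditions: Dess–Martin periodinane, pyridine, CH2Cl2, 0 °C to rt
Reagents that add atoms: none
Why: Dess–Martin oxidation of the benzylic alcohol under buffered, non-enolising conditions, so that C3 next to the new ketone is not epimerised.

Step 21
Reactants: 24 perbenzylated 6-iodo trimer; 26 unit 1 ketone (1.5 equiv)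
Product: 28 tertiary alcohol tetramer (C4 of unit 1 bears OH and C6 of unit 2; aryl expected trans to the 3-benzyloxy group), via aryllithium 27 (not isolated)
Conditions: n-BuLi (1.05 equiv), THF, −78 °C; then 26, −78 to −40 °C
Reagents that add atoms: none
Why: Iodine–lithium exchange (much faster than bromine–lithium exchange, so the unit 4 bromide stays) and 1,2-addition of the aryllithium to the flavan-4-one from the face opposite the 2-aryl and 3-benzyloxy groups; the carbinol centre is removed in step 22.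

Step 22
Reactants: 28 tertiary alcohol tetramer
Product: 29 perbenzylated tetramer (unit 4 8-bromo; unit 1 C4 aryl cis to C3–O)
Conditions: n-Bu3SnH, CF3CO2H, CH2Cl2, 0 °C
Reagents that add atoms: none
Why: Ionic hydrogenation: the acid ionises the tertiary benzylic alcohol and hydride enters the C4 cation on the face opposite the cis 2-aryl and 3-benzyloxy groups, which places the C4 aryl cis to C3–O (4α, all-cis unit 1).

Step 23
Reactants: 29 perbenzylated tetramer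
Product: 30 CNP0120618.3 (target)
Conditions: H2 (1 atm), Pd(OH)2/C, NaOAc, THF/MeOH/H2O, rt
Reagents that add atoms: none
Why: Catalytic hydrogenolysis cleaves the 20 benzyl ethers and the aryl C–Br bond in one operation; the acetate buffer takes up HBr so that the acid-labile interflavan bonds and all stereocentres are kept.

**Compound list**

1 | (−)-epicatechin | O[C@@H]1Cc2c(O)cc(O)cc2O[C@@H]1c1ccc(O)c(O)c1 | starting material
2 | 5,7,3',4'-tetra-O-benzylepicatechin | c1c(OCc9ccccc9)cc(OCc9ccccc9)c2c1O[C@H](c1ccc(OCc9ccccc9)c(OCc9ccccc9)c1)[C@H](O)C2 | intermediate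
3 | 3,5,7,3',4'-penta-O-benzylepicatechin | c1c(OCc9ccccc9)cc(OCc9ccccc9)c2c1O[C@H](c1ccc(OCc9ccccc9)c(OCc9ccccc9)c1)[C@H](OCc9ccccc9)C2 | intermediate
4 | 8-bromo-3,5,7,3',4'-penta-O-benzylepicatechin | Brc1c(OCc9ccccc9)cc(OCc9ccccc9)c2c1O[C@H](c1ccc(OCc9ccccc9)c(OCc9ccccc9)c1)[C@H](OCc9ccccc9)C2 | intermediate
5 | 4β-(2-ethoxyethoxy)-3,5,7,3',4'-penta-O-benzylepicatechin | c1c(OCc9ccccc9)cc(OCc9ccccc9)c2c1O[C@H](c1ccc(OCc9ccccc9)c(OCc9ccccc9)c1)[C@H](OCc9ccccc9)[C@H]2OCCOCC | intermediate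
6 | 8-iodo-4β-(2-ethoxyethoxy)-3,5,7,3',4'-penta-O-benzylepicatechin | Ic1c(OCc9ccccc9)cc(OCc9ccccc9)c2c1O[C@H](c1ccc(OCc9ccccc9)c(OCc9ccccc9)c1)[C@H](OCc9ccccc9)[C@H]2OCCOCC | intermediate
7 | unit 3–4 dimer: 8-iodo-penta-O-benzylepicatechin-(4β→6)-8-bromo-penta-O-benzylepicatechin | Ic1c(OCc9ccccc9)cc(OCc9ccccc9)c3c1O[C@H](c1ccc(OCc9ccccc9)c(OCc9ccccc9)c1)[C@H](OCc9ccccc9)[C@H]3c1c(OCc9ccccc9)c(Br)c3c(c1OCc9ccccc9)C[C@@H](OCc9ccccc9)[C@@H](c1ccc(OCc9ccccc9)c(OCc9ccccc9)c1)O3 | intermediate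
8 | 3,5-bis(benzyloxy)phenol | Oc1cc(OCc9ccccc9)cc(OCc9ccccc9)c1 | starting material
9 | [3,5-bis(benzyloxy)phenoxy]triisopropylsilane | CC(C)[Si](Oc1cc(OCc9ccccc9)cc(OCc9ccccc9)c1)(C(C)C)C(C)C | intermediate
10 | [2,6-bis(benzyloxy)-4-(triisopropylsilyloxy)phenyl]lithium (not isolated) | [Li]c1c(OCc9ccccc9)cc(O[Si](C(C)C)(C(C)C)C(C)C)cc1OCc9ccccc9 | intermediate
11 | [3,5-bis(benzyloxy)-4-iodophenoxy]triisopropylsilane | Ic1c(OCc9ccccc9)cc(O[Si](C(C)C)(C(C)C)C(C)C)cc1OCc9ccccc9 | intermediate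
12 | 3,5-bis(benzyloxy)-4-iodophenol | Oc1cc(OCc9ccccc9)c(I)c(OCc9ccccc9)c1 | intermediate
13 | 2,4-bis(benzyloxy)-6-hydroxy-3-iodobenzaldehyde | O=Cc1c(O)cc(OCc9ccccc9)c(I)c1OCc9ccccc9 | intermediate
14 | 2,4-bis(benzyloxy)-6-(tert-butyldimethylsilyloxy)-3-iodobenzaldehyde | O=Cc1c(O[Si](C)(C)C(C)(C)C)cc(OCc9ccccc9)c(I)c1OCc9ccccc9 | intermediate
15 | 8-(chloromagnesio) unit 3–4 dimer (not isolated) | Cl[Mg]c1c(OCc9ccccc9)cc(OCc9ccccc9)c3c1O[C@H](c1ccc(OCc9ccccc9)c(OCc9ccccc9)c1)[C@H](OCc9ccccc9)[C@H]3c1c(OCc9ccccc9)c(Br)c3c(c1OCc9ccccc9)C[C@@H](OCc9ccccc9)[C@@H](c1ccc(OCc9ccccc9)c(OCc9ccccc9)c1)O3 | intermediate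
16 | [2,4-bis(benzyloxy)-6-(tert-butyldimethylsilyloxy)-3-iodophenyl](C8 of unit 3 of the dimer)methanol, carbinol epimers | OC(c1c(OCc9ccccc9)cc(OCc9ccccc9)c3c1O[C@H](c1ccc(OCc9ccccc9)c(OCc9ccccc9)c1)[C@H](OCc9ccccc9)[C@H]3c1c(OCc9ccccc9)c(Br)c3c(c1OCc9ccccc9)C[C@@H](OCc9ccccc9)[C@@H](c1ccc(OCc9ccccc9)c(OCc9ccccc9)c1)O3)c1c(O[Si](C)(C)C(C)(C)C)cc(OCc9ccccc9)c(I)c1OCc9ccccc9 | intermediate
17 | [2,4-bis(benzyloxy)-6-hydroxy-3-iodophenyl](C8 of unit 3 of the dimer)methanol, carbinol epimers (key-step precursor) | OC(c1c(OCc9ccccc9)cc(OCc9ccccc9)c3c1O[C@H](c1ccc(OCc9ccccc9)c(OCc9ccccc9)c1)[C@H](OCc9ccccc9)[C@H]3c1c(OCc9ccccc9)c(Br)c3c(c1OCc9ccccc9)C[C@@H](OCc9ccccc9)[C@@H](c1ccc(OCc9ccccc9)c(OCc9ccccc9)c1)O3)c1c(O)cc(OCc9ccccc9)c(I)c1OCc9ccccc9 | intermediate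
18 | 3,4-bis(benzyloxy)benzaldehyde | O=Cc1ccc(OCc9ccccc9)c(OCc9ccccc9)c1 | starting material
19 | 1,2-bis(benzyloxy)-4-ethynylbenzene | C#Cc1ccc(OCc9ccccc9)c(OCc9ccccc9)c1 | intermediate
20 | (Z)-2-[3,4-bis(benzyloxy)phenyl]ethenyl acetate | CC(=O)O/C=C\c1ccc(OCc9ccccc9)c(OCc9ccccc9)c1 | intermediate
21 | (E)-ortho-quinone methide: 3,5-bis(benzyloxy)-4-iodo-6-[(dimer-8-yl)methylidene]cyclohexa-2,4-dien-1-one (not isolated) | O=C1C=C(OCc9ccccc9)C(I)=C(OCc9ccccc9)/C1=C\c1c(OCc9ccccc9)cc(OCc9ccccc9)c3c1O[C@H](c1ccc(OCc9ccccc9)c(OCc9ccccc9)c1)[C@H](OCc9ccccc9)[C@H]3c1c(OCc9ccccc9)c(Br)c3c(c1OCc9ccccc9)C[C@@H](OCc9ccccc9)[C@@H](c1ccc(OCc9ccccc9)c(OCc9ccccc9)c1)O3 | intermediate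
22 | unit 2–3–4 trimer, unit 2 = 3-O-acetyl-6-iodo-5,7,3',4'-tetra-O-benzyl-ent-epicatechin (2S,3S, all-cis), C4→C8 of unit 3 (key-step product) | Ic1c(OCc9ccccc9)cc2c(c1OCc9ccccc9)[C@H](c1c(OCc9ccccc9)cc(OCc9ccccc9)c3c1O[C@H](c1ccc(OCc9ccccc9)c(OCc9ccccc9)c1)[C@H](OCc9ccccc9)[C@H]3c1c(OCc9ccccc9)c(Br)c3c(c1OCc9ccccc9)C[C@@H](OCc9ccccc9)[C@@H](c1ccc(OCc9ccccc9)c(OCc9ccccc9)c1)O3)[C@H](OC(C)=O)[C@H](c1ccc(OCc9ccccc9)c(OCc9ccccc9)c1)O2 | intermediate
23 | trimer with free 3-OH on unit 2 | Ic1c(OCc9ccccc9)cc2c(c1OCc9ccccc9)[C@H](c1c(OCc9ccccc9)cc(OCc9ccccc9)c3c1O[C@H](c1ccc(OCc9ccccc9)c(OCc9ccccc9)c1)[C@H](OCc9ccccc9)[C@H]3c1c(OCc9ccccc9)c(Br)c3c(c1OCc9ccccc9)C[C@@H](OCc9ccccc9)[C@@H](c1ccc(OCc9ccccc9)c(OCc9ccccc9)c1)O3)[C@H](O)[C@H](c1ccc(OCc9ccccc9)c(OCc9ccccc9)c1)O2 | intermediate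
24 | perbenzylated 6-iodo trimer | Ic1c(OCc9ccccc9)cc2c(c1OCc9ccccc9)[C@H](c1c(OCc9ccccc9)cc(OCc9ccccc9)c3c1O[C@H](c1ccc(OCc9ccccc9)c(OCc9ccccc9)c1)[C@H](OCc9ccccc9)[C@H]3c1c(OCc9ccccc9)c(Br)c3c(c1OCc9ccccc9)C[C@@H](OCc9ccccc9)[C@@H](c1ccc(OCc9ccccc9)c(OCc9ccccc9)c1)O3)[C@H](OCc9ccccc9)[C@H](c1ccc(OCc9ccccc9)c(OCc9ccccc9)c1)O2 | intermediate
25 | 4β-hydroxy-3,5,7,3',4'-penta-O-benzylepicatechin | c9ccccc9COc1cc(OCc9ccccc9)c2c(c1)O[C@H](c1ccc(OCc9ccccc9)c(OCc9ccccc9)c1)[C@H](OCc9ccccc9)[C@H]2O | intermediate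
26 | (2R,3S)-3,5,7-tris(benzyloxy)-2-[3,4-bis(benzyloxy)phenyl]chroman-4-one | c9ccccc9COc1cc(OCc9ccccc9)c2c(c1)O[C@H](c1ccc(OCc9ccccc9)c(OCc9ccccc9)c1)[C@H](OCc9ccccc9)C2=O | intermediate
27 | 6-lithio perbenzylated trimer (not isolated) | [Li]c1c(OCc9ccccc9)cc2c(c1OCc9ccccc9)[C@H](c1c(OCc9ccccc9)cc(OCc9ccccc9)c3c1O[C@H](c1ccc(OCc9ccccc9)c(OCc9ccccc9)c1)[C@H](OCc9ccccc9)[C@H]3c1c(OCc9ccccc9)c(Br)c3c(c1OCc9ccccc9)C[C@@H](OCc9ccccc9)[C@@H](c1ccc(OCc9ccccc9)c(OCc9ccccc9)c1)O3)[C@H](OCc9ccccc9)[C@H](c1ccc(OCc9ccccc9)c(OCc9ccccc9)c1)O2 | intermediate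
28 | tertiary alcohol tetramer (unit 1 C4: OH cis and unit 2 aryl trans to C3–O) | c9ccccc9COc1cc(OCc9ccccc9)c2c(c1)O[C@H](c1ccc(OCc9ccccc9)c(OCc9ccccc9)c1)[C@H](OCc9ccccc9)[C@@]2(O)c1c(OCc9ccccc9)cc2c(c1OCc9ccccc9)[C@H](c1c(OCc9ccccc9)cc(OCc9ccccc9)c3c1O[C@H](c1ccc(OCc9ccccc9)c(OCc9ccccc9)c1)[C@H](OCc9ccccc9)[C@H]3c1c(OCc9ccccc9)c(Br)c3c(c1OCc9ccccc9)C[C@@H](OCc9ccccc9)[C@@H](c1ccc(OCc9ccccc9)c(OCc9ccccc9)c1)O3)[C@H](OCc9ccccc9)[C@H](c1ccc(OCc9ccccc9)c(OCc9ccccc9)c1)O2 | intermediate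
29 | perbenzylated tetramer, unit 4 8-bromo | c9ccccc9COc1cc(OCc9ccccc9)c2c(c1)O[C@H](c1ccc(OCc9ccccc9)c(OCc9ccccc9)c1)[C@H](OCc9ccccc9)[C@@H]2c1c(OCc9ccccc9)cc2c(c1OCc9ccccc9)[C@H](c1c(OCc9ccccc9)cc(OCc9ccccc9)c3c1O[C@H](c1ccc(OCc9ccccc9)c(OCc9ccccc9)c1)[C@H](OCc9ccccc9)[C@H]3c1c(OCc9ccccc9)c(Br)c3c(c1OCc9ccccc9)C[C@@H](OCc9ccccc9)[C@@H](c1ccc(OCc9ccccc9)c(OCc9ccccc9)c1)O3)[C@H](OCc9ccccc9)[C@H](c1ccc(OCc9ccccc9)c(OCc9ccccc9)c1)O2 | intermediate
30 | CNP0120618.3 | Oc1cc(O)c2c(c1)O[C@H](c1ccc(O)c(O)c1)[C@H](O)[C@@H]2c1c(O)cc2c(c1O)[C@H](c1c(O)cc(O)c3c1O[C@H](c1ccc(O)c(O)c1)[C@H](O)[C@H]3c1c(O)cc3c(c1O)C[C@@H](O)[C@@H](c1ccc(O)c(O)c1)O3)[C@H](O)[C@H](c1ccc(O)c(O)c1)O2 | target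

**Step count and risks**

Total: 23 steps. Longest linear sequence: 13 steps (steps 1, 2, 4, 5, 6, 12, 13, 16, 17, 18, 21, 22, 23; the branch from 8 is equally long).

Steps most likely to fail:

1. Step 16 (proposed new method). The enol acetate may be too weak a nucleophile for the strongly stabilised quinone methide. The addition may become stepwise, so that the alkene geometry is lost or an acetoxonium ion scrambles C2. The exo mode, the wrong face (catalyst mismatched with the dimer) or decay of 21 may win.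
 Fallback, from 17 back to 23, by known reaction types. Commercial 1-[3,4-bis(benzyloxy)phenyl]ethanone is converted with NH2OH·HCl/pyridine into its oxime F1 and this with iron powder, Ac2O and AcOH into N-{1-[3,4-bis(benzyloxy)phenyl]ethenyl}acetamide F2. With 3,3'-bis(2,4,6-triisopropylphenyl)-1,1'-binaphthalene-2,2'-diyl hydrogen phosphate of the handedness that delivers the C4 configuration drawn for F3, 17 again gives 21, and F2 adds through its terminal carbon to the methide carbon (the established enantioselective enamide addition to ortho-quinone methides). Closure of the phenol on the N-acyliminium carbon gives the 2-acetamidochroman F3, which on warming with TsOH loses acetamide to give the 2,4-diaryl-4H-chromene F4, whose C4 is already set. Hydroboration (BH3·SMe2, then H2O2/NaOH) should add H to C2 and OH to C3 on the face opposite the C4 aryl group and give the 2,3-trans-3,4-trans alcohol F5 with the two aryl groups cis. Dess–Martin oxidation gives the flavan-3-one F6, and LiBH(s-Bu)3 at −78 °C should deliver hydride on the face opposite both aryl groups, which gives the all-cis alcohol 23 and bypasses steps 16 and 17.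

2. Step 21. The crowded aryllithium 27 (lithium between two benzyloxy groups on a trimer) may deprotonate ketone 26 at C3 instead of adding, bromine–lithium exchange at unit 4 may compete, and the acid of step 22 then acts on a tetramer with two acid-labile interflavan bonds.
 Fallback, from 10 and 26 back to 29: unit 1 is joined to ring A before the cycloaddition, so that the ketone addition and the acidic reduction are run on small fragments. The aryllithium 10 (made as in step 8, no iodine added) is added to 26 to give the tertiary alcohol F7, and n-Bu3SnH/CF3CO2H reduces it to the 4-aryl flavan F8 (aryl cis to C3–O). Bu4NF gives the phenol F9, MgCl2/Et3N/(CH2O)n formylates one of its two equivalent ortho positions to the salicylaldehyde F10, and t-BuMe2SiCl/imidazole gives the silyl ether F11. Arylmagnesium 15 adds to F11 to give the carbinol F12, and Bu4NF/AcOH frees the phenol in F13. The phosphoric acid of step 16 with 20 converts F13 through the ortho-quinone methide F14 into the tetramer acetate F15. K2CO3/MeOH gives the alcohol F16, and NaH/BnBr gives 29.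

3. Step 12. The doubly ortho-substituted arylmagnesium 15 may add only slowly to the crowded, electron-rich aldehyde 14, and the silyl group may move from the phenol oxygen to the new alkoxide and set off early loss of the benzylic oxygen.
 Fallback, from 15 and 12 back to 17: the roles are reversed. 15 is quenched with DMF to give the dimer 8-carbaldehyde F17. Phenol 12 is converted with EtMgBr in toluene into its bromomagnesium phenoxide F18, which should add through its ortho carbon to F17 in a magnesium-chelated ortho-hydroxyalkylation of the phenol and give 17 directly, so that steps 11 and 13 are not needed.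

**Further compounds**

F1 | step 16 | 1-[3,4-bis(benzyloxy)phenyl]ethanone oxime | CC(=NO)c1ccc(OCc9ccccc9)c(OCc9ccccc9)c1
F2 | step 16 | N-{1-[3,4-bis(benzyloxy)phenyl]ethenyl}acetamide | CC(=O)NC(=C)c1ccc(OCc9ccccc9)c(OCc9ccccc9)c1
F3 | step 16 | 2-acetamido-2-aryl-4-(dimer-8-yl)chroman of unit 2 (C2 epimers) | Ic1c(OCc9ccccc9)cc2c(c1OCc9ccccc9)[C@H](c1c(OCc9ccccc9)cc(OCc9ccccc9)c3c1O[C@H](c1ccc(OCc9ccccc9)c(OCc9ccccc9)c1)[C@H](OCc9ccccc9)[C@H]3c1c(OCc9ccccc9)c(Br)c3c(c1OCc9ccccc9)C[C@@H](OCc9ccccc9)[C@@H](c1ccc(OCc9ccccc9)c(OCc9ccccc9)c1)O3)CC(NC(C)=O)(c1ccc(OCc9ccccc9)c(OCc9ccccc9)c1)O2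
F4 | step 16 | 2-aryl-4-(dimer-8-yl)-4H-chromene of unit 2 | Ic1c(OCc9ccccc9)cc2c(c1OCc9ccccc9)[C@H](c1c(OCc9ccccc9)cc(OCc9ccccc9)c3c1O[C@H](c1ccc(OCc9ccccc9)c(OCc9ccccc9)c1)[C@H](OCc9ccccc9)[C@H]3c1c(OCc9ccccc9)c(Br)c3c(c1OCc9ccccc9)C[C@@H](OCc9ccccc9)[C@@H](c1ccc(OCc9ccccc9)c(OCc9ccccc9)c1)O3)C=C(c1ccc(OCc9ccccc9)c(OCc9ccccc9)c1)O2
F5 | step 16 | trimer 3-ol, unit 2 2,3-trans-3,4-trans (aryl groups cis) | Ic1c(OCc9ccccc9)cc2c(c1OCc9ccccc9)[C@H](c1c(OCc9ccccc9)cc(OCc9ccccc9)c3c1O[C@H](c1ccc(OCc9ccccc9)c(OCc9ccccc9)c1)[C@H](OCc9ccccc9)[C@H]3c1c(OCc9ccccc9)c(Br)c3c(c1OCc9ccccc9)C[C@@H](OCc9ccccc9)[C@@H](c1ccc(OCc9ccccc9)c(OCc9ccccc9)c1)O3)[C@@H](O)[C@H](c1ccc(OCc9ccccc9)c(OCc9ccccc9)c1)O2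
F6 | step 16 | trimer with unit 2 as flavan-3-one (2,4-cis) | Ic1c(OCc9ccccc9)cc2c(c1OCc9ccccc9)[C@H](c1c(OCc9ccccc9)cc(OCc9ccccc9)c3c1O[C@H](c1ccc(OCc9ccccc9)c(OCc9ccccc9)c1)[C@H](OCc9ccccc9)[C@H]3c1c(OCc9ccccc9)c(Br)c3c(c1OCc9ccccc9)C[C@@H](OCc9ccccc9)[C@@H](c1ccc(OCc9ccccc9)c(OCc9ccccc9)c1)O3)C(=O)[C@H](c1ccc(OCc9ccccc9)c(OCc9ccccc9)c1)O2
F7 | step 21 | unit 1 tertiary alcohol with 2,6-bis(benzyloxy)-4-(triisopropylsilyloxy)phenyl at C4 | c9ccccc9COc1cc(OCc9ccccc9)c2c(c1)O[C@H](c1ccc(OCc9ccccc9)c(OCc9ccccc9)c1)[C@H](OCc9ccccc9)[C@@]2(O)c1c(OCc9ccccc9)cc(O[Si](C(C)C)(C(C)C)C(C)C)cc1OCc9ccccc9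
F8 | step 21 | 4α-[2,6-bis(benzyloxy)-4-(triisopropylsilyloxy)phenyl]-penta-O-benzylepicatechin | c9ccccc9COc1cc(OCc9ccccc9)c2c(c1)O[C@H](c1ccc(OCc9ccccc9)c(OCc9ccccc9)c1)[C@H](OCc9ccccc9)[C@@H]2c1c(OCc9ccccc9)cc(O[Si](C(C)C)(C(C)C)C(C)C)cc1OCc9ccccc9
F9 | step 21 | 4α-[2,6-bis(benzyloxy)-4-hydroxyphenyl]-penta-O-benzylepicatechin | c9ccccc9COc1cc(OCc9ccccc9)c2c(c1)O[C@H](c1ccc(OCc9ccccc9)c(OCc9ccccc9)c1)[C@H](OCc9ccccc9)[C@@H]2c1c(OCc9ccccc9)cc(O)cc1OCc9ccccc9
F10 | step 21 | salicylaldehyde carrying unit 1 | c9ccccc9COc1cc(OCc9ccccc9)c2c(c1)O[C@H](c1ccc(OCc9ccccc9)c(OCc9ccccc9)c1)[C@H](OCc9ccccc9)[C@@H]2c1c(OCc9ccccc9)cc(O)c(C=O)c1OCc9ccccc9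
F11 | step 21 | tert-butyldimethylsilyl ether of F10 | c9ccccc9COc1cc(OCc9ccccc9)c2c(c1)O[C@H](c1ccc(OCc9ccccc9)c(OCc9ccccc9)c1)[C@H](OCc9ccccc9)[C@@H]2c1c(OCc9ccccc9)cc(O[Si](C)(C)C(C)(C)C)c(C=O)c1OCc9ccccc9
F12 | step 21 | silyl-protected diaryl carbinol carrying unit 1 (carbinol epimers) | c9ccccc9COc1cc(OCc9ccccc9)c2c(c1)O[C@H](c1ccc(OCc9ccccc9)c(OCc9ccccc9)c1)[C@H](OCc9ccccc9)[C@@H]2c4c(OCc9ccccc9)cc(O[Si](C)(C)C(C)(C)C)c(C(O)c1c(OCc9ccccc9)cc(OCc9ccccc9)c3c1O[C@H](c1ccc(OCc9ccccc9)c(OCc9ccccc9)c1)[C@H](OCc9ccccc9)[C@H]3c1c(OCc9ccccc9)c(Br)c3c(c1OCc9ccccc9)C[C@@H](OCc9ccccc9)[C@@H](c1ccc(OCc9ccccc9)c(OCc9ccccc9)c1)O3)c4OCc9ccccc9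
F13 | step 21 | ortho-hydroxy diaryl carbinol carrying unit 1 (carbinol epimers) | c9ccccc9COc1cc(OCc9ccccc9)c2c(c1)O[C@H](c1ccc(OCc9ccccc9)c(OCc9ccccc9)c1)[C@H](OCc9ccccc9)[C@@H]2c4c(OCc9ccccc9)cc(O)c(C(O)c1c(OCc9ccccc9)cc(OCc9ccccc9)c3c1O[C@H](c1ccc(OCc9ccccc9)c(OCc9ccccc9)c1)[C@H](OCc9ccccc9)[C@H]3c1c(OCc9ccccc9)c(Br)c3c(c1OCc9ccccc9)C[C@@H](OCc9ccccc9)[C@@H](c1ccc(OCc9ccccc9)c(OCc9ccccc9)c1)O3)c4OCc9ccccc9
F14 | step 21 | (E)-ortho-quinone methide carrying unit 1 | c9ccccc9COc1cc(OCc9ccccc9)c2c(c1)O[C@H](c1ccc(OCc9ccccc9)c(OCc9ccccc9)c1)[C@H](OCc9ccccc9)[C@@H]2C4=C(OCc9ccccc9)/C(=C\c1c(OCc9ccccc9)cc(OCc9ccccc9)c3c1O[C@H](c1ccc(OCc9ccccc9)c(OCc9ccccc9)c1)[C@H](OCc9ccccc9)[C@H]3c1c(OCc9ccccc9)c(Br)c3c(c1OCc9ccccc9)C[C@@H](OCc9ccccc9)[C@@H](c1ccc(OCc9ccccc9)c(OCc9ccccc9)c1)O3)C(=O)C=C4OCc9ccccc9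
F15 | step 21 | tetramer with 3-O-acetyl on unit 2 | c9ccccc9COc1cc(OCc9ccccc9)c2c(c1)O[C@H](c1ccc(OCc9ccccc9)c(OCc9ccccc9)c1)[C@H](OCc9ccccc9)[C@@H]2c1c(OCc9ccccc9)cc2c(c1OCc9ccccc9)[C@H](c1c(OCc9ccccc9)cc(OCc9ccccc9)c3c1O[C@H](c1ccc(OCc9ccccc9)c(OCc9ccccc9)c1)[C@H](OCc9ccccc9)[C@H]3c1c(OCc9ccccc9)c(Br)c3c(c1OCc9ccccc9)C[C@@H](OCc9ccccc9)[C@@H](c1ccc(OCc9ccccc9)c(OCc9ccccc9)c1)O3)[C@H](OC(C)=O)[C@H](c1ccc(OCc9ccccc9)c(OCc9ccccc9)c1)O2
F16 | step 21 | tetramer with free 3-OH on unit 2 | c9ccccc9COc1cc(OCc9ccccc9)c2c(c1)O[C@H](c1ccc(OCc9ccccc9)c(OCc9ccccc9)c1)[C@H](OCc9ccccc9)[C@@H]2c1c(OCc9ccccc9)cc2c(c1OCc9ccccc9)[C@H](c1c(OCc9ccccc9)cc(OCc9ccccc9)c3c1O[C@H](c1ccc(OCc9ccccc9)c(OCc9ccccc9)c1)[C@H](OCc9ccccc9)[C@H]3c1c(OCc9ccccc9)c(Br)c3c(c1OCc9ccccc9)C[C@@H](OCc9ccccc9)[C@@H](c1ccc(OCc9ccccc9)c(OCc9ccccc9)c1)O3)[C@H](O)[C@H](c1ccc(OCc9ccccc9)c(OCc9ccccc9)c1)O2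
F17 | step 12 | unit 3–4 dimer 8-carbaldehyde (unit 4 8-bromo) | O=Cc1c(OCc9ccccc9)cc(OCc9ccccc9)c3c1O[C@H](c1ccc(OCc9ccccc9)c(OCc9ccccc9)c1)[C@H](OCc9ccccc9)[C@H]3c1c(OCc9ccccc9)c(Br)c3c(c1OCc9ccccc9)C[C@@H](OCc9ccccc9)[C@@H](c1ccc(OCc9ccccc9)c(OCc9ccccc9)c1)O3
F18 | step 12 | bromomagnesium 3,5-bis(benzyloxy)-4-iodophenoxide | Br[Mg]Oc1cc(OCc9ccccc9)c(I)c(OCc9ccccc9)c1
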